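**Retrosynthetic overview**
- Halogens last: the ring C–Br and C–Cl are delivered to a 4-methylcyclohex-3-en-1-ol under control of its tertiary alkoxide (chloride syn to O, bromine anti).
- Key bond is the tertiary C–O bond of that carbinol: it is made by transannular alkoxymercuration from a ring carbinol whose configuration comes from a Shi epoxidation (C–O) of a 1,4-cyclohexadiene. The oxygen bridge is then opened reductively, with a bromide as the trigger.
- Six-membered ring (second ring): cobalt-catalysed [4+2] cycloaddition of a cyclopentyl alkyne with isoprene.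
- Cyclopentane (first ring, with its C–Br and quaternary carbon): catalytic enantioselective bromonium cyclization of the enol acetate of melonal; the aldehyde is then homologated to the alkyne.
- Ring order: cyclopentane, then cyclohexadiene, then the temporary oxygen bridge in and out, then halogenation.

Assumption: substrates, building blocks, intermediates and products carry numbers, other reagents stand on the Conditions line; ring locants C1 (carbinol), C3 (CHBr), C4 (CClMe) and C6 in the text are those of the target's six-membered ring.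

**Step 1**
Reactants: 1 2,6-dimethylhept-5-enal (melonal, racemic); 2 acetic anhydride
Product: 3 2,6-dimethylhepta-1,5-dien-1-yl acetate (E/Z mixture)
Conditions: Ac2O, KOAc (0.2 equiv), 140 °C
Reagents that add atoms: none
Why: Enol acetylation (O-acylation of the aldehyde enol) gives the latent carbon nucleophile; both alkene isomers serve because this geometry is lost in step 2.

**Step 2**
Reactants: 3 2,6-dimethylhepta-1,5-dien-1-yl acetate
Product: 5 (1R,3S)-3-bromo-1,2,2-trimethylcyclopentane-1-carbaldehyde, via O-acetyl oxocarbenium ion 4 (not isolated)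
Conditions: NBS (1.1 equiv), (R)-BINOL-derived N-triflyl thiophosphoramide (10 mol%), toluene/CH2Cl2, −78 °C; then aq. NaHCO3
Reagents that add atoms: N-bromosuccinimide, O=C1CCC(=O)N1Br
Why: Proposed new method: the chiral Lewis-base catalyst transfers Br+ to one face of the prenyl alkene (more electron-rich and less hindered than the enol acetate), the enol acetate carbon closes the five-membered ring on the tertiary bromonium carbon through an envelope transition state that places Br and the bulkier acyl-bearing arm cis, and ion 4 loses its acetyl group on work-up, so the CHBr carbon is set by the catalyst and the quaternary carbon by the ring closure; the closest known reaction type is the chiral Lewis-base-catalysed enantioselective bromonium polyene cyclization with arene terminators, combined with enol-acetate-terminated cation–olefin cyclization.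

**Step 3**
Reactants: 5 (1R,3S)-3-bromo-1,2,2-trimethylcyclopentane-1-carbaldehyde; 6 dimethyl (1-diazo-2-oxopropyl)phosphonate
Product: 7 (1S,3S)-3-bromo-1-ethynyl-1,2,2-trimethylcyclopentane
Conditions: K2CO3, MeOH, 0 °C to rt
Reagents that add atoms: none
Why: Seyferth–Gilbert homologation (Ohira–Bestmann variant) converts the non-enolisable aldehyde into the terminal alkyne under mild base, leaving both stereocenters and the secondary bromide untouched.

**Step 4**
Reactants: 7 (1S,3S)-3-bromo-1-ethynyl-1,2,2-trimethylcyclopentane; 8 isoprene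
Product: 9 1-[(1S,3S)-3-bromo-1,2,2-trimethylcyclopentyl]-4-methylcyclohexa-1,4-diene
Conditions: CoBr2(dppe) (10 mol%), Zn (20 mol%), ZnI2 (20 mol%), CH2Cl2, rt
Reagents that add atoms: none
Why: Cobalt-catalysed neutral [4+2] cycloaddition (Hilt type) of an unactivated terminal alkyne with isoprene; the dppe ligand gives the 1,4-disubstituted cyclohexa-1,4-diene and no stereocenter is formed.

**Step 5**
Reactants: 9 1-[(1S,3S)-3-bromo-1,2,2-trimethylcyclopentyl]-4-methylcyclohexa-1,4-diene
Product: 10 (1S,6R)-4-[(1S,3S)-3-bromo-1,2,2-trimethylcyclopentyl]-1-methyl-7-oxabicyclo[4.1.0]hept-3-ene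
Conditions: D-fructose-derived Shi ketone (30 mol%), KHSO5 (as 2KHSO5·KHSO4·K2SO4), K2CO3, Bu4NHSO4, MeCN/CH2(OMe)2/aq. buffer pH 10.5, 0 °C
Reagents that add atoms: potassium peroxymonosulfate, [K+].[O-]S(=O)(=O)OO
Why: Shi asymmetric epoxidation: the chiral dioxirane reacts only at the unhindered methyl-substituted alkene, and its spiro transition state picks one alkene face irrespective of the remote cyclopentane (this ketone enantiomer is the one predicted by that model), which sets the oxygen configuration at C4 and C3.

**Step 6**
Reactants: 10 (1S,6R)-4-[(1S,3S)-3-bromo-1,2,2-trimethylcyclopentyl]-1-methyl-7-oxabicyclo[4.1.0]hept-3-ene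
Product: 11 (1S,6S)-6-bromo-4-[(1S,3S)-3-bromo-1,2,2-trimethylcyclopentyl]-1-methylcyclohex-3-en-1-ol
Conditions: Li2NiBr4, THF, 0 °C; aq. work-up
Reagents that add atoms: dilithium tetrabromonickelate, [Li+].[Li+].[Br-].[Br-].[Br-].[Br-].[Ni+2]
Why: Regioselective SN2 epoxide opening (bromohydrin formation): bromide attacks the secondary epoxide carbon with inversion, so Br ends trans to the tertiary hydroxyl, whose configuration from step 5 is kept.

**Step 7**
Reactants: 11 (1S,6S)-6-bromo-4-[(1S,3S)-3-bromo-1,2,2-trimethylcyclopentyl]-1-methylcyclohex-3-en-1-ol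
Product: 13 (1S,2S,4R)-2-bromo-4-[(1R,3S)-3-bromo-1,2,2-trimethylcyclopentyl]-1-methyl-7-oxabicyclo[2.2.1]heptane, via organomercury trifluoroacetate 12 (not isolated)
Conditions: Hg(O2CCF3)2, CH2Cl2, −20 °C; then NaBH4, aq. NaOH, 0 °C
Reagents that add atoms: none
Why: Intramolecular alkoxymercuration–demercuration (Markovnikov oxymercuration): the C4 hydroxyl can reach C1 only across the ring from its own face (boat transition state, as in 1,4-cineole formation), so the new tertiary C1–O bond forms cis to the C4–O bond and C1 is fixed relative to the catalyst-set carbons without a free neopentyl cation.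

**Step 8**
Reactants: 13 (1S,2S,4R)-2-bromo-4-[(1R,3S)-3-bromo-1,2,2-trimethylcyclopentyl]-1-methyl-7-oxabicyclo[2.2.1]heptane
Product: 14 (1R)-1-[(1R,3S)-3-bromo-1,2,2-trimethylcyclopentyl]-4-methylcyclohex-3-en-1-ol
Conditions: Zn dust, AcOH, EtOH, 40 °C
Reagents that add atoms: none
Why: Boord-type reductive β-elimination: zinc reduces the C3–Br bond that is antiperiplanar to the bridging C4–O bond and the alkoxide leaves, which restores the trisubstituted alkene and frees the C1 alcohol with its configuration intact, while the cyclopentyl bromide has no β-leaving group and survives.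

**Step 9**
Reactants: 14 (1R)-1-[(1R,3S)-3-bromo-1,2,2-trimethylcyclopentyl]-4-methylcyclohex-3-en-1-ol
Product: 16 (1R,3S,4S)-3-bromo-1-[(1R,3S)-3-bromo-1,2,2-trimethylcyclopentyl]-4-chloro-4-methylcyclohexan-1-ol, via chlorotitanium alkoxide 15 (not isolated)
Conditions: ClTi(OiPr)3 (1.2 equiv), CH2Cl2/hexane, rt (iPrOH removed in vacuo); then NBS (1.1 equiv), −20 °C; aq. NaHCO3
Reagents that add atoms: N-bromosuccinimide, O=C1CCC(=O)N1Br; chlorotitanium triisopropoxide, CC(C)O[Ti](Cl)(OC(C)C)OC(C)C
Why: Proposed new method: NBS forms the bromonium ion reversibly on either alkene face, but only the one anti to the titanium alkoxide can be opened from within, the Ti-bound chloride reaching the tertiary C4 on the alkoxide face through a boat-like transition state (the 1,4-geometry oxygen uses in cineole-type bromoetherification), which gives Cl cis and Br trans to OH, an arrangement that ordinary trans-diaxial ionic addition does not give; the closest known reaction type is the titanium-alkoxide-directed bromochlorination of allylic alcohols with NBS/ClTi(OiPr)3.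

**Compound list**
1 | 2,6-dimethylhept-5-enal (melonal, racemic) | CC(C)=CCCC(C)C=O | starting material
2 | acetic anhydride | CC(=O)OC(C)=O | starting material
3 | 2,6-dimethylhepta-1,5-dien-1-yl acetate (E/Z mixture) | CC(=O)OC=C(C)CCC=C(C)C | intermediate
4 | O-acetyl oxocarbenium ion of 5 (acetyl group on the aldehyde oxygen) | CC1(C)[C@@H](Br)CC[C@@]1(C)C=[O+]C(C)=O | intermediate
5 | (1R,3S)-3-bromo-1,2,2-trimethylcyclopentane-1-carbaldehyde (Br cis to CHO) | CC1(C)[C@@H](Br)CC[C@@]1(C)C=O | intermediate
6 | dimethyl (1-diazo-2-oxopropyl)phosphonate | COP(=O)(OC)C(=[N+]=[N-])C(C)=O | starting material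
7 | (1S,3S)-3-bromo-1-ethynyl-1,2,2-trimethylcyclopentane | CC1(C)[C@@H](Br)CC[C@@]1(C)C#C | intermediate
8 | isoprene (2-methylbuta-1,3-diene) | C=CC(C)=C | starting material
9 | 1-[(1S,3S)-3-bromo-1,2,2-trimethylcyclopentyl]-4-methylcyclohexa-1,4-diene | CC1(C)[C@@H](Br)CC[C@@]1(C)C1=CCC(C)=CC1 | intermediate
10 | (1S,6R)-4-[(1S,3S)-3-bromo-1,2,2-trimethylcyclopentyl]-1-methyl-7-oxabicyclo[4.1.0]hept-3-ene | CC1(C)[C@@H](Br)CC[C@@]1(C)C1=CC[C@]2(C)O[C@@H]2C1 | intermediate
11 | (1S,6S)-6-bromo-4-[(1S,3S)-3-bromo-1,2,2-trimethylcyclopentyl]-1-methylcyclohex-3-en-1-ol (Br trans to OH) | CC1(C)[C@@H](Br)CC[C@@]1(C)C1=CC[C@](C)(O)[C@@H](Br)C1 | intermediate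
12 | organomercury trifluoroacetate: 13 carrying HgO2CCF3 on C5 of the oxabicycle, anti to the oxygen bridge | CC1(C)[C@@H](Br)CC[C@@]1(C)[C@@]1(O2)[C@@H]([Hg]OC(=O)C(F)(F)F)C[C@@]2(C)[C@@H](Br)C1 | intermediate
13 | (1S,2S,4R)-2-bromo-4-[(1R,3S)-3-bromo-1,2,2-trimethylcyclopentyl]-1-methyl-7-oxabicyclo[2.2.1]heptane (Br anti to the oxygen bridge) | CC1(C)[C@@H](Br)CC[C@@]1(C)[C@@]1(O2)CC[C@@]2(C)[C@@H](Br)C1 | intermediate
14 | (1R)-1-[(1R,3S)-3-bromo-1,2,2-trimethylcyclopentyl]-4-methylcyclohex-3-en-1-ol | CC1(C)[C@@H](Br)CC[C@@]1(C)[C@@]1(O)CCC(C)=CC1 | intermediate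
15 | chlorobis(propan-2-olato)titanium alkoxide of 14 | CC1(C)[C@@H](Br)CC[C@@]1(C)[C@@]1(O[Ti](Cl)(OC(C)C)OC(C)C)CCC(C)=CC1 | intermediate
16 | (1R,3S,4S)-3-bromo-1-[(1R,3S)-3-bromo-1,2,2-trimethylcyclopentyl]-4-chloro-4-methylcyclohexan-1-ol (CNP0116087.1) | CC1(C)[C@@H](Br)CC[C@@]1(C)[C@@]1(O)CC[C@](C)(Cl)[C@@H](Br)C1 | target

**Totals and risks**
Total step count: 9. Longest linear sequence: 9 steps (1 to 16).

The three steps most likely to fail:

- **Step 2 (proposed new method).** The risks are direct α-bromination of the enol acetate, low enantioselectivity, and the wrong cis/trans ratio at the quaternary carbon. Fallback with known chemistry: setting out from 3, a racemic bromonium cyclization with the reagent Et2SBr·SbCl5Br in MeNO2 at −25 °C, followed by aqueous work-up, gives 5 together with its enantiomer (1S,3R)-3-bromo-1,2,2-trimethylcyclopentane-1-carbaldehyde F1. Preparative chromatography on a chiral stationary phase removes F1, and the route is rejoined at 5.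

- **Step 9 (proposed new method).** The risks are delivery of chloride to C3 instead of C4, and capture of the bromonium ion by the oxygen itself, which gives back 13 (this can be returned through step 8). Fallback with known reaction types: setting out from 14, hydroxyl-directed epoxidation with VO(acac)2/tBuOOH gives the cis-epoxy alcohol (1R,3R,6S)-3-[(1R,3S)-3-bromo-1,2,2-trimethylcyclopentyl]-6-methyl-7-oxabicyclo[4.1.0]heptan-3-ol F2. Li2NiBr4 opens it at the secondary carbon to (1S,2S,4R)-2-bromo-4-[(1R,3S)-3-bromo-1,2,2-trimethylcyclopentyl]-1-methylcyclohexane-1,4-diol F3. SOCl2/pyridine then converts the less hindered methyl-bearing tertiary hydroxyl into the chloride with retention through the bromonium ion, arriving at 16. The bromide opening in this fallback goes against the usual trans-diaxial preference, so it is a weaker option than step 9.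

- **Step 7.** The risks are slow mercuration of the neopentyl-type alkene and halide abstraction by the mercury salt. Fallback: setting out from 11, a hydrogen-atom-transfer hydroalkoxylation (radical-polar crossover) with a Co(salen) catalyst, N-fluoro-2,4,6-trimethylpyridinium tetrafluoroborate and PhSiH3 closes the same oxygen bridge and returns to the route at 13. This fallback makes no new compound (F0).

**Further compounds**
F1 | step 2 | (1S,3R)-3-bromo-1,2,2-trimethylcyclopentane-1-carbaldehyde | CC1(C)[C@H](Br)CC[C@]1(C)C=O
F2 | step 9 | (1R,3R,6S)-3-[(1R,3S)-3-bromo-1,2,2-trimethylcyclopentyl]-6-methyl-7-oxabicyclo[4.1.0]heptan-3-ol | CC1(C)[C@@H](Br)CC[C@@]1(C)[C@@]1(O)CC[C@]2(C)O[C@@H]2C1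
F3 | step 9 | (1S,2S,4R)-2-bromo-4-[(1R,3S)-3-bromo-1,2,2-trimethylcyclopentyl]-1-methylcyclohexane-1,4-diol | CC1(C)[C@@H](Br)CC[C@@]1(C)[C@@]1(O)CC[C@](C)(O)[C@@H](Br)C1
F0 | step 7 | none | none
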